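**Compound numbering used throughout:** 1 2,4,6-trihydroxybenzaldehyde; 2 its 4,6-bis-pivalate; 3 3-chloro-3-methylbut-1-yne; 4 aryl dimethylpropargyl ether; 5 allenyl phenol (not isolated); 6 chromene aldehyde; 7 chroman aldehyde (not isolated); 8 benzylic alcohol; 9 2-(2-hydroxy-4-methoxyphenyl)acetic acid; 10 its methyl ester; 11 benzyl aryl ether; 12 diazo ester; 13 cis-dihydrobenzofuran ester; 14 triol; 15 target.

## The problem

The target is a cis-fused pterocarpan, (6aS,11aS)-6a,11a-dihydro-6H-benzofuro[3,2-c]chromene (rings A–D), with 9-OMe on ring D, a free 3-OH on ring A and a 2,2-dimethyldihydropyran fused on the C1–C2 bond of ring A through O1. Its only stereocentres, C6a and C11a, are the two ends of the bond shared by dihydrofuran ring B and dihydropyran ring C; only the cis fusion is strain-free, so C11a follows C6a thermodynamically, but nothing in the molecule can induce the absolute configuration at C6a. Ring A is a fully differentiated phloroglucinol (O1 in the dimethylpyran, O3 free, O5 in ring C; C2 and C11b each between two oxygens), so every annulation on it has a linear/angular alternative. The C11a–O11 bond is a benzyl aryl ether on a 2,4,6-trioxygenated arene with a free para hydroxyl: it ionises to a quinone methide with acid or with base and heat and is open to hydrogenolysis, which rules out methyl-ether protection (9-OMe must survive), late strong acid and late hydrogenation. The benzylic CH2 of the dimethylchroman on C2 is as activated as C11a, so oxidative ring closures face a site-selectivity problem. The feature the plan uses: C11a–H is a benzylic C–H α to O11 lying 1,5 to C6a through O11–C10a–C6b of ring D, and C6a carries only ring D, H and the one-carbon unit C6. With C6 as an ester, C6a is the carbon of an aryl/ester carbene and C11a the methylene of an aryl benzyl ether, so the B/C fusion bond C6a–C11a can be made by enantioselective C–H insertion, closing ring B and setting both stereocentres at once.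

## Retrosynthesis

**15 ⇒ 14 (cut O5–C6, ring C).** The last ring is closed at a primary, non-stereogenic carbon by intramolecular Mitsunobu etherification of triol 14. The classical last cut, O11–C11a, would need acid on the most labile bond; here that bond is already in place and the closure is neutral. The para hydroxyl O3–H cannot reach C6, so no phenol differentiation is needed.

**14 ⇒ 13 (functional-group change).** C6 is a methyl ester and both ring-A phenols are pivalates in 13; one hydride operation gives 14. Pivalates need no acid or hydrogenolysis for removal, and they keep ring A electron-poor through every earlier step, so the C11a–O11 ether is not ionisable until the end.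

**13 ⇒ 12 (cut C6a–C11a, key step).** Cutting C6a–C6b (Heck-type) or C11a–C11b (Friedel–Crafts) would keep a chromene or chromanol and the intact C11a–C6a–C6 chain of isoflavonoid chemistry. Cutting the fusion bond itself removes ring B and both stereocentres and leaves the achiral diazo ester 12, two arenes joined by an OCH2 link. The forward reaction must be a 1,5-C–H insertion with catalyst control of both new centres.

**12 ⇒ 11 ⇒ 8 + 10 (cut O11–C11a as an ether).** Diazo transfer to arylacetate 11, which is the Mitsunobu ether of benzylic alcohol 8 and phenol 10. The two halves of the molecule are joined through a C–O bond under neutral conditions, so the route is convergent.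

**8 ⇒ 6 ⇒ 4 ⇒ 2 + 3 ⇒ 1 (ring A regiochemistry).** The formyl carbon of 1 is C11a. Its hydrogen bond keeps one ortho hydroxyl free during bis-pivaloylation (2); that oxygen becomes O1 and takes the dimethylpropargyl group of 3 (4). The aromatic propargyl Claisen rearrangement of 4 can reach only the one free ortho carbon (C2), so chromene 6 has the pyran on O1/C2 with no regiochemical alternative. Alkene hydrogenation and aldehyde reduction give 8.

**10 ⇒ 9.** Fischer esterification of the ring-D hydroxy acid.

## Roads not taken

**Alternative 1 (the obvious route):** cut O11–C11a and take ring C from an isoflavone. Pyrano-isoflavone A1 would be reduced by Ru–TsDPEN asymmetric transfer hydrogenation with dynamic kinetic resolution through the isoflavanone to cis-isoflavan-4-ol A2, which closes to 15 with acid. A1 needs a deoxybenzoin/C1 assembly on the phloroglucinol, separate protection of 7-OH and 2′-OH beside the chelated 5-OH used for the propargyl/Claisen annulation, and then the removal of three oxidation levels from C2–C4 that were only just built. The 5-alkoxy group peri to the ketone hinders the reduction and makes the 4-ol ionise readily. The chosen plan joins two halves by an ether, has a single redox adjustment (ester to CH2) and sets both centres in a C–C bond-forming step.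

**Alternative 2:** cut C6a–C6b and O11–C11a together (Heck oxyarylation). 2H-Chromene A3 and 2-iodo-5-methoxyphenol A4 with Pd(II)/Ag(I) would give the cis-pterocarpan in one step, but as a racemate, since no reliable enantioselective version exists. A3 requires annulating an unsubstituted pyran on the phloroglucinol with the linear/angular ambiguity unsolved, and its very electron-rich styrene is prone to oxidation and polymerisation.

**Alternative 3:** add H2 to a flat precursor (dearomatisation). Pterocarpene A5 would be hydrogenated enantioselectively across the benzofuran C6a=C11a bond, setting both centres. The tetrasubstituted 2-aryl-3-alkyl benzofuran bond inside a rigid tetracycle lies outside the substrate range of known benzofuran hydrogenation catalysts (2- or 3-monosubstituted). The product's C11a–O11 bond is at risk of hydrogenolysis under the same conditions, and A5 needs a longer run-up (arylcoumarin or coumestan and lactone reduction) than 12.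

Key step: step 8

Assumption: 2-(2-hydroxy-4-methoxyphenyl)acetic acid (9) is taken as a catalogue compound.
Assumption: Rh2(R-PTTL)4 is taken to give the (2S,3R) ester 13; the sense of induction follows the catalyst antipode, so Rh2(S-PTTL)4 is used instead if the opposite sense is found on this substrate.

## Route

Step 1
Reactants: 1 2,4,6-trihydroxybenzaldehyde
Product: 2 4-formyl-5-hydroxy-1,3-phenylene bis(2,2-dimethylpropanoate)
Conditions: PivCl (2.05 equiv), Et3N, CH2Cl2, −20 → 0 °C
Reagents that add atoms: pivaloyl chloride, CC(C)(C)C(=O)Cl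
Why: Selective O-acylation; the para hydroxyl and one ortho hydroxyl react, while the remaining ortho hydroxyl is held in the six-membered hydrogen bond to the formyl group and is the least nucleophilic, as in the usual 4,6-bis-protection of 2,4,6-trihydroxyaryl carbonyl compounds.

Step 2
Reactants: 2 4-formyl-5-hydroxy-1,3-phenylene bis(2,2-dimethylpropanoate); 3 3-chloro-3-methylbut-1-yne
Product: 4 4-formyl-5-[(2-methylbut-3-yn-2-yl)oxy]-1,3-phenylene bis(2,2-dimethylpropanoate)
Conditions: DBU, CuCl2·2H2O (cat.), MeCN, 0 °C
Reagents that add atoms: none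
Why: Copper-catalysed O-propargylation of a phenol with a tertiary propargyl chloride, a method suited to electron-poor phenols; the hindered pivalates should tolerate DBU at 0 °C.

Step 3
Reactants: 4 4-formyl-5-[(2-methylbut-3-yn-2-yl)oxy]-1,3-phenylene bis(2,2-dimethylpropanoate)
Product: 6 8-formyl-2,2-dimethyl-2H-chromene-5,7-diyl bis(2,2-dimethylpropanoate), via allenyl phenol 5 (not isolated)
Conditions: xylenes, 140 °C
Reagents that add atoms: none
Why: Aromatic propargyl Claisen rearrangement, then 1,5-H shift and oxa-6π electrocyclisation; the only free ortho position of the ether oxygen is the future C2, so the pyran can only form on O1/C2.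

Step 4
Reactants: 6 8-formyl-2,2-dimethyl-2H-chromene-5,7-diyl bis(2,2-dimethylpropanoate)
Product: 8 8-(hydroxymethyl)-2,2-dimethyl-3,4-dihydro-2H-chromene-5,7-diyl bis(2,2-dimethylpropanoate), via chroman aldehyde 7 (not isolated)
Conditions: H2 (1 atm), 10% Pd/C, EtOAc, rt; filter; BH3·THF, THF, 0 °C; MeOH
Reagents that add atoms: none
Why: Heterogeneous hydrogenation of the cis-disubstituted chromene alkene, then borane reduction of the aldehyde; borane delivers the alcohol as a boron alkoxide, so no free alkoxide sits next to the ortho pivalate and O-to-O acyl migration is avoided.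

Step 5
Reactants: 9 2-(2-hydroxy-4-methoxyphenyl)acetic acid
Product: 10 methyl 2-(2-hydroxy-4-methoxyphenyl)acetate
Conditions: MeOH, H2SO4 (cat.), reflux; neutralise before concentration
Reagents that add atoms: methanol, CO
Why: Fischer esterification; in excess methanol the equilibrium lies on the side of the open hydroxy ester.

Step 6
Reactants: 8 8-(hydroxymethyl)-2,2-dimethyl-3,4-dihydro-2H-chromene-5,7-diyl bis(2,2-dimethylpropanoate); 10 methyl 2-(2-hydroxy-4-methoxyphenyl)acetate
Product: 11 methyl 2-[2-({5,7-bis[(2,2-dimethylpropanoyl)oxy]-2,2-dimethyl-3,4-dihydro-2H-chromen-8-yl}methoxy)-4-methoxyphenyl]acetate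
Conditions: PPh3, DIAD, THF, 0 °C → rt
Reagents that add atoms: none
Why: Mitsunobu etherification of a phenol with a primary benzylic alcohol under neutral conditions; the pivalates make the benzylic centre react by SN2 and not through a free cation, so O-alkylation should prevail.

Step 7
Reactants: 11 methyl 2-[2-({5,7-bis[(2,2-dimethylpropanoyl)oxy]-2,2-dimethyl-3,4-dihydro-2H-chromen-8-yl}methoxy)-4-methoxyphenyl]acetate
Product: 12 methyl 2-[2-({5,7-bis[(2,2-dimethylpropanoyl)oxy]-2,2-dimethyl-3,4-dihydro-2H-chromen-8-yl}methoxy)-4-methoxyphenyl]-2-diazoacetate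
Conditions: p-ABSA, DBU, MeCN, 0 °C → rt
Reagents that add atoms: 4-acetamidobenzenesulfonyl azide, CC(=O)Nc1ccc(cc1)S(=O)(=O)N=[N+]=[N-]
Why: Regitz diazo transfer to an arylacetate, the standard entry to aryldiazoacetates.

Step 8
Reactants: 12 methyl 2-[2-({5,7-bis[(2,2-dimethylpropanoyl)oxy]-2,2-dimethyl-3,4-dihydro-2H-chromen-8-yl}methoxy)-4-methoxyphenyl]-2-diazoacetate
Product: 13 methyl (2S,3R)-2-{5,7-bis[(2,2-dimethylpropanoyl)oxy]-2,2-dimethyl-3,4-dihydro-2H-chromen-8-yl}-6-methoxy-2,3-dihydro-1-benzofuran-3-carboxylate
Conditions: Rh2(R-PTTL)4 (1–2 mol%), toluene, −60 °C, slow addition of 12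
Reagents that add atoms: none
Why: The catalyst turns 12 into a rhodium-bound donor/acceptor carbene at C6a (ring D donor, CO2Me acceptor), which inserts into one of the two enantiotopic benzylic C11a–H bonds of the ArCH2–O11 ether through a three-centre, hydride-transfer-like transition state. The closest known reaction is the chiral dirhodium(II) carboxylate-catalysed intramolecular C–H insertion of methyl 2-(2-benzyloxyphenyl)-2-diazoacetates to cis-2-aryl-2,3-dihydrobenzofuran-3-carboxylates. Ring B (O11–C11a–C6a–C6b–C10a) closes by 1,5-insertion to a five-membered ring; no other ring forms here. C6a is set by the carbene face left open by the phthalimido wall of the catalyst and C11a by which enantiotopic hydrogen is delivered to that face, the cis relation (ring A aryl syn to CO2Me) being the kinetic outcome of this catalyst class at low temperature. The step needs site selectivity (C11a–H against addition to ring A, pivalate C–H bonds and carbene dimerisation) and cis/enantioselectivity: the 1,5-geometry, activation of C11a–H by O11 and the aryl group, full substitution of both ortho positions of ring A and slow addition secure the first, the catalyst the second. The two pivalates keep ring A from being so electron-rich that hydride transfer runs on to a free benzylic cation and leaves the concerted pathway. Partial loss of the cis relation would be tolerable, since C11a is corrected thermodynamically once ring C is closed and only the C6a configuration is carried to the target.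

Step 9
Reactants: 13 methyl (2S,3R)-2-{5,7-bis[(2,2-dimethylpropanoyl)oxy]-2,2-dimethyl-3,4-dihydro-2H-chromen-8-yl}-6-methoxy-2,3-dihydro-1-benzofuran-3-carboxylate
Product: 14 8-[(2S,3S)-3-(hydroxymethyl)-6-methoxy-2,3-dihydro-1-benzofuran-2-yl]-2,2-dimethyl-3,4-dihydro-2H-chromene-5,7-diol
Conditions: DIBAL-H (excess), CH2Cl2, −78 → −20 °C; aq. Rochelle salt
Reagents that add atoms: none
Why: One hydride operation reduces the methyl ester to the primary alcohol and cleaves both aryl pivalates; the reagent is non-basic, so C6a (α to the ester) should not epimerise, and hydride reduction of phenolic 2-aryl-2,3-dihydrobenzofuran-3-carboxylates to the alcohols is a known reaction type.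

Step 10
Reactants: 14 8-[(2S,3S)-3-(hydroxymethyl)-6-methoxy-2,3-dihydro-1-benzofuran-2-yl]-2,2-dimethyl-3,4-dihydro-2H-chromene-5,7-diol
Product: 15 (6aS,11aS)-3-hydroxy-9-methoxy-6a,11a-dihydro-6H-benzofuro[3,2-c]chromene carrying a 2,2-dimethyl-3,4-dihydro-2H-pyran ring fused at C1–C2 through O1 (CNP0207547.1)
Conditions: PPh3, DIAD (betaine pre-formed at 0 °C), THF (0.01 M), 0 °C → rt
Reagents that add atoms: none
Why: Intramolecular Mitsunobu etherification; O5–H attacks the activated C6 in a 6-exo-tet closure of ring C, O3–H cannot reach, and no stereocentre is touched. Pre-forming the betaine keeps free azodicarboxylate away from the electron-rich ring.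

## Compound list

1 | 2,4,6-trihydroxybenzaldehyde | O=Cc1c(O)cc(O)cc1O | starting material
2 | 4-formyl-5-hydroxy-1,3-phenylene bis(2,2-dimethylpropanoate) | O=Cc1c(O)cc(OC(=O)C(C)(C)C)cc1OC(=O)C(C)(C)C | intermediate
3 | 3-chloro-3-methylbut-1-yne | CC(C)(Cl)C#C | starting material
4 | 4-formyl-5-[(2-methylbut-3-yn-2-yl)oxy]-1,3-phenylene bis(2,2-dimethylpropanoate) | O=Cc1c(OC(C)(C)C#C)cc(OC(=O)C(C)(C)C)cc1OC(=O)C(C)(C)C | intermediate
5 | 4-formyl-5-hydroxy-6-(3-methylbuta-1,2-dien-1-yl)-1,3-phenylene bis(2,2-dimethylpropanoate) (allenyl phenol, not isolated) | O=Cc1c(O)c(C=C=C(C)C)c(OC(=O)C(C)(C)C)cc1OC(=O)C(C)(C)C | intermediate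
6 | 8-formyl-2,2-dimethyl-2H-chromene-5,7-diyl bis(2,2-dimethylpropanoate) | O=Cc1c(OC(=O)C(C)(C)C)cc(OC(=O)C(C)(C)C)c2C=CC(C)(C)Oc12 | intermediate
7 | 8-formyl-2,2-dimethyl-3,4-dihydro-2H-chromene-5,7-diyl bis(2,2-dimethylpropanoate) (not isolated) | O=Cc1c(OC(=O)C(C)(C)C)cc(OC(=O)C(C)(C)C)c2CCC(C)(C)Oc12 | intermediate
8 | 8-(hydroxymethyl)-2,2-dimethyl-3,4-dihydro-2H-chromene-5,7-diyl bis(2,2-dimethylpropanoate) | OCc1c(OC(=O)C(C)(C)C)cc(OC(=O)C(C)(C)C)c2CCC(C)(C)Oc12 | intermediate
9 | 2-(2-hydroxy-4-methoxyphenyl)acetic acid | OC(=O)Cc1ccc(OC)cc1O | starting material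
10 | methyl 2-(2-hydroxy-4-methoxyphenyl)acetate | COC(=O)Cc1ccc(OC)cc1O | intermediate
11 | methyl 2-[2-({5,7-bis[(2,2-dimethylpropanoyl)oxy]-2,2-dimethyl-3,4-dihydro-2H-chromen-8-yl}methoxy)-4-methoxyphenyl]acetate | COC(=O)Cc1ccc(OC)cc1OCc1c(OC(=O)C(C)(C)C)cc(OC(=O)C(C)(C)C)c2CCC(C)(C)Oc12 | intermediate
12 | methyl 2-[2-({5,7-bis[(2,2-dimethylpropanoyl)oxy]-2,2-dimethyl-3,4-dihydro-2H-chromen-8-yl}methoxy)-4-methoxyphenyl]-2-diazoacetate | COC(=O)C(=[N+]=[N-])c1ccc(OC)cc1OCc1c(OC(=O)C(C)(C)C)cc(OC(=O)C(C)(C)C)c2CCC(C)(C)Oc12 | intermediate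
13 | methyl (2S,3R)-2-{5,7-bis[(2,2-dimethylpropanoyl)oxy]-2,2-dimethyl-3,4-dihydro-2H-chromen-8-yl}-6-methoxy-2,3-dihydro-1-benzofuran-3-carboxylate (cis) | COc1ccc2c(c1)O[C@H](c1c(OC(=O)C(C)(C)C)cc(OC(=O)C(C)(C)C)c3c1OC(C)(C)CC3)[C@@H]2C(=O)OC | intermediate
14 | 8-[(2S,3S)-3-(hydroxymethyl)-6-methoxy-2,3-dihydro-1-benzofuran-2-yl]-2,2-dimethyl-3,4-dihydro-2H-chromene-5,7-diol (cis) | COc1ccc2c(c1)O[C@H](c1c(O)cc(O)c3c1OC(C)(C)CC3)[C@@H]2CO | intermediate
15 | (6aS,11aS)-3-hydroxy-9-methoxy-pterocarpan with 2,2-dimethyl-3,4-dihydro-2H-pyran fused at C1–C2 through O1 (CNP0207547.1) | COc1ccc2c(c1)O[C@@H]1c3c(cc(O)c4c3OC(C)(C)CC4)OC[C@H]21 | target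

## Step count and risks

Total steps: 10. Longest linear sequence: 9 (steps 1–4 and 6–10; step 5 is the one-step ring-D branch).

**Step 8 (key step).** The benzylic methylene is flanked by two ortho substituents, so the concerted 1,5-insertion may be slowed until carbene dimerisation, addition to ring A or a stepwise hydride-transfer/recombination pathway takes over and cis- and enantioselectivity erode. Fallback (auxiliary-controlled aldol in place of carbene insertion; sets out from 6 and 9, returns at 14 and, for epimeric material, at 15): 9 is treated with PivCl/Et3N to give the O-pivaloylated mixed anhydride F1, which acylates lithiated (R)-4-benzyloxazolidin-2-one to the N-acyl oxazolidinone F2. Compound 6 is hydrogenated and 7 isolated. The Evans syn-aldol reaction of F2 with 7 (Bu2BOTf, iPr2NEt, CH2Cl2, −78 °C) gives the (2R,3R) aldol adduct F3, in which the auxiliary fixes C6a. LiAlH4 (THF, −20 → 0 °C) removes the auxiliary and the three pivalates to give the pentol F4. With PPTS the benzylic carbinol ionises and is captured by the ring-D phenol, giving 14 together with its C11a epimer, the trans-dihydrobenzofuran triol F5. Both go through step 10; the trans-fused pterocarpan F6 formed from F5 should isomerise to 15 under the same mild acid by reversible ionisation of C11a–O11. The acid exposure must be short, because elimination from the C11a cation would erode C6a.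

**Step 9.** Once the pivalates are cleaved, ionisation of C11a–O11 from the aluminium phenoxides and hydride addition to the resulting quinone methide (reductive opening of ring B) may compete, as may C11a epimerisation on work-up. Fallback (hydride never meets a free phenoxide, and ring C closes at the moment of unmasking; sets out from 13, returns at 15): SN2 demethylation of the ester (LiI, EtOAc, reflux) gives the bis-pivalate carboxylic acid F7. BH3·THF (0 °C) reduces the acid selectively to the bis-pivalate primary alcohol F8. MsCl/Et3N gives the mesylate F9. K2CO3 in MeOH then cleaves the pivalates, and the liberated O5 phenoxide displaces the mesylate to give 15.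

**Step 10.** Intermolecular O-alkylation, attack of the azodicarboxylate on the electron-rich resorcinol-type ring and C11a epimerisation before closure may compete with the 6-exo-tet etherification. Fallback (halide/Williamson sequence in place of redox condensation; sets out from 14, returns at 15): PPh3/I2/imidazole (CH2Cl2, 0 °C) converts the primary alcohol selectively into the iodide F10, and Cs2CO3 in MeCN closes ring C by phenoxide displacement.

**Step 2.** O-Alkylation of the chelated, electron-poor phenol may be slow, so that acyl transfer from the aryl pivalates to DBU or phenoxide and elimination of the propargyl chloride compete. Fallback (ethers carried through the base and heat steps, esters installed afterwards; sets out from 1, returns at 7): MOMCl/iPr2NEt gives the bis-MOM aldehyde F11. The same propargylation with 3 gives the propargyl ether F12, and heating gives, through the allenyl phenol F13, the chromene F14. Hydrogenation (H2, Pd/C) gives the chroman aldehyde F15 and HCl/MeOH the dihydroxy chroman aldehyde F16. Exhaustive pivaloylation (PivCl, Et3N, DMAP) then gives 7, which enters the borane reduction of step 4.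

## Further compounds

F1 | step 8 | 2,2-dimethylpropanoic 2-{2-[(2,2-dimethylpropanoyl)oxy]-4-methoxyphenyl}acetic anhydride | COc1ccc(CC(=O)OC(=O)C(C)(C)C)c(OC(=O)C(C)(C)C)c1
F2 | step 8 | (4R)-4-benzyl-3-(2-{2-[(2,2-dimethylpropanoyl)oxy]-4-methoxyphenyl}acetyl)-1,3-oxazolidin-2-one | COc1ccc(CC(=O)N2C(=O)OC[C@H]2Cc2ccccc2)c(OC(=O)C(C)(C)C)c1
F3 | step 8 | (4R)-4-benzyl-3-[(2R,3R)-3-{5,7-bis[(2,2-dimethylpropanoyl)oxy]-2,2-dimethyl-3,4-dihydro-2H-chromen-8-yl}-3-hydroxy-2-{2-[(2,2-dimethylpropanoyl)oxy]-4-methoxyphenyl}propanoyl]-1,3-oxazolidin-2-one | O=C(N1C(=O)OC[C@H]1Cc1ccccc1)[C@H](c1ccc(OC)cc1OC(=O)C(C)(C)C)[C@@H](O)c1c(OC(=O)C(C)(C)C)cc(OC(=O)C(C)(C)C)c2CCC(C)(C)Oc12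
F4 | step 8 | (1R,2S)-1-(5,7-dihydroxy-2,2-dimethyl-3,4-dihydro-2H-chromen-8-yl)-2-(2-hydroxy-4-methoxyphenyl)propane-1,3-diol | OC[C@H](c1ccc(OC)cc1O)[C@@H](O)c1c(O)cc(O)c2CCC(C)(C)Oc12
F5 | step 8 | 8-[(2R,3S)-3-(hydroxymethyl)-6-methoxy-2,3-dihydro-1-benzofuran-2-yl]-2,2-dimethyl-3,4-dihydro-2H-chromene-5,7-diol (trans) | COc1ccc2c(c1)O[C@@H](c1c(O)cc(O)c3c1OC(C)(C)CC3)[C@@H]2CO
F6 | step 8 | (6aS,11aR)-trans-fused isomer of 15 | COc1ccc2c(c1)O[C@H]1c3c(cc(O)c4c3OC(C)(C)CC4)OC[C@H]21
F7 | step 9 | (2S,3R)-2-{5,7-bis[(2,2-dimethylpropanoyl)oxy]-2,2-dimethyl-3,4-dihydro-2H-chromen-8-yl}-6-methoxy-2,3-dihydro-1-benzofuran-3-carboxylic acid | COc1ccc2c(c1)O[C@H](c1c(OC(=O)C(C)(C)C)cc(OC(=O)C(C)(C)C)c3c1OC(C)(C)CC3)[C@@H]2C(O)=O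
F8 | step 9 | 8-[(2S,3S)-3-(hydroxymethyl)-6-methoxy-2,3-dihydro-1-benzofuran-2-yl]-2,2-dimethyl-3,4-dihydro-2H-chromene-5,7-diyl bis(2,2-dimethylpropanoate) | COc1ccc2c(c1)O[C@H](c1c(OC(=O)C(C)(C)C)cc(OC(=O)C(C)(C)C)c3c1OC(C)(C)CC3)[C@@H]2CO
F9 | step 9 | 8-[(2S,3S)-6-methoxy-3-{[(methylsulfonyl)oxy]methyl}-2,3-dihydro-1-benzofuran-2-yl]-2,2-dimethyl-3,4-dihydro-2H-chromene-5,7-diyl bis(2,2-dimethylpropanoate) | COc1ccc2c(c1)O[C@H](c1c(OC(=O)C(C)(C)C)cc(OC(=O)C(C)(C)C)c3c1OC(C)(C)CC3)[C@@H]2COS(C)(=O)=O
F10 | step 10 | 8-[(2S,3R)-3-(iodomethyl)-6-methoxy-2,3-dihydro-1-benzofuran-2-yl]-2,2-dimethyl-3,4-dihydro-2H-chromene-5,7-diol | COc1ccc2c(c1)O[C@H](c1c(O)cc(O)c3c1OC(C)(C)CC3)[C@@H]2CI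
F11 | step 2 | 2-hydroxy-4,6-bis(methoxymethoxy)benzaldehyde | O=Cc1c(O)cc(OCOC)cc1OCOC
F12 | step 2 | 2,4-bis(methoxymethoxy)-6-[(2-methylbut-3-yn-2-yl)oxy]benzaldehyde | O=Cc1c(OC(C)(C)C#C)cc(OCOC)cc1OCOC
F13 | step 2 | 2-hydroxy-4,6-bis(methoxymethoxy)-3-(3-methylbuta-1,2-dien-1-yl)benzaldehyde | O=Cc1c(O)c(C=C=C(C)C)c(OCOC)cc1OCOC
F14 | step 2 | 5,7-bis(methoxymethoxy)-2,2-dimethyl-2H-chromene-8-carbaldehyde | O=Cc1c(OCOC)cc(OCOC)c2C=CC(C)(C)Oc12
F15 | step 2 | 5,7-bis(methoxymethoxy)-2,2-dimethyl-3,4-dihydro-2H-chromene-8-carbaldehyde | O=Cc1c(OCOC)cc(OCOC)c2CCC(C)(C)Oc12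
F16 | step 2 | 5,7-dihydroxy-2,2-dimethyl-3,4-dihydro-2H-chromene-8-carbaldehyde | O=Cc1c(O)cc(O)c2CCC(C)(C)Oc12
A1 | alternative 1 | 5-hydroxy-9-(2-hydroxy-4-methoxyphenyl)-2,2-dimethyl-3,4-dihydro-2H,10H-pyrano[2,3-f]chromen-10-one (pyrano-isoflavone) | O=C1C(c2ccc(OC)cc2O)=COc2cc(O)c3CCC(C)(C)Oc3c12
A2 | alternative 1 | cis-isoflavan-4-ol, (3S,4S) in isoflavan numbering, with the same A-ring pyran and free 7-OH and 2′-OH | O[C@H]1[C@@H](c2ccc(OC)cc2O)COc2cc(O)c3CCC(C)(C)Oc3c12
A3 | alternative 2 | 2,2-dimethyl-3,4-dihydro-2H,8H-pyrano[2,3-f]chromen-5-ol | Oc1cc2OCC=Cc2c2OC(C)(C)CCc12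
A4 | alternative 2 | 2-iodo-5-methoxyphenol | COc1ccc(I)c(O)c1
A5 | alternative 3 | pterocarpene (6a,11a-didehydro analogue of 15) | COc1ccc2c(c1)oc1c2COc2cc(O)c3CCC(C)(C)Oc3c12
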